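**Retrosynthetic overview**
Target = palmitate of methyl isocupressate (normal labdane, 4S,5R,9S,10R); last disconnections are the C15-O acyl bond and C8=C17 (Wittig on the 8-ketone, C9 set by equilibration).
Key disconnection: C5-C10 and C6-C7 together, by intramolecular Diels-Alder reaction of an acyclic triene: 2-silyloxydiene C7=C8(OSi)-C9=C10 plus E vinyl sulfone C5=C6 (PhSO2 on C6 as removable activator).
Enabling feature: ring B is a cyclohexane whose C8 carries only the exocyclic methylene (a masked carbonyl, hence an enol-ether diene carbon) and whose C5-C6 edge is an unsubstituted two-carbon unit; ring A shares the C5-C10 bond, so C1-C2-C3-C4 is a four-atom tether with the quaternary C4 stereocentre next to the dienophile.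
Triene = two fragments of similar size joined at C1-C10 by B-alkyl Suzuki-Miyaura coupling: the E enol triflate of a 3-alkylpentane-2,4-dione (C7-C10, C20, side chain C11-C16) and a vinyl sulfone from (S)-malate (C1-C6, C18, C19; C4 by two Fráter-Seebach alkylations).
Ring order: rings A and B are closed together in step 14; nothing cyclic exists before it and no ring is formed after it.

Key step: step 14

Remark: labdane numbering (C1-C20) is used for all intermediates; it is assumed that the second alkylation of the malate dianion takes the same face as the first, so that the order allyl then methyl gives the (4S) centre.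

Step 1
Reactants: 1 tert-butyl(but-3-yn-1-yloxy)dimethylsilane
Product: 3 (E)-5-(tert-butyldimethylsilyloxy)-3-methylpent-2-en-1-ol, via alkenylalane 2 (not isolated)
Conditions: Me3Al, Cp2ZrCl2 (cat.), CH2Cl2, 0 °C to rt; then n-BuLi, THF, -78 °C; (CH2O)n, -78 °C to rt
Reagents that add atoms: trimethylaluminium C[Al](C)C; formaldehyde (from paraformaldehyde) C=O
Why: Negishi carboalumination adds CH3 and Al syn across the terminal alkyne with Al on the terminal carbon, and hydroxymethylation of the derived alanate retains the geometry, so the later 13E alkene is fixed here (no stereocentre).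

Step 2
Reactants: 3 (E)-5-(tert-butyldimethylsilyloxy)-3-methylpent-2-en-1-ol
Product: 4 (E)-5-(tert-butyldimethylsilyloxy)-1-(tert-butyldiphenylsilyloxy)-3-methylpent-2-ene
Conditions: TBDPSCl, imidazole, DMF, rt
Reagents that add atoms: tert-butyl(chloro)diphenylsilane CC(C)(C)[Si](Cl)(c1ccccc1)c1ccccc1
Why: Silyl ether formation at the only free hydroxyl, with TBDPS chosen because it survives the mild acid of step 3 and everything up to step 16.

Step 3
Reactants: 4 (E)-5-(tert-butyldimethylsilyloxy)-1-(tert-butyldiphenylsilyloxy)-3-methylpent-2-ene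
Product: 5 (E)-5-(tert-butyldiphenylsilyloxy)-3-methylpent-3-en-1-ol
Conditions: PPTS (cat.), MeOH, rt
Reagents that add atoms: none
Why: Selective desilylation by acid-catalysed methanolysis, which cleaves the unhindered primary TBS ether much faster than the TBDPS ether.

Step 4
Reactants: 5 (E)-5-(tert-butyldiphenylsilyloxy)-3-methylpent-3-en-1-ol
Product: 6 (E)-tert-butyl[(5-iodo-3-methylpent-2-en-1-yl)oxy]diphenylsilane
Conditions: I2, PPh3, imidazole, CH2Cl2, 0 °C to rt
Reagents that add atoms: iodine II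
Why: Appel-type iodination of the primary alcohol by SN2 displacement of the oxyphosphonium, which leaves the trisubstituted alkene untouched.

Step 5
Reactants: 6 (E)-tert-butyl[(5-iodo-3-methylpent-2-en-1-yl)oxy]diphenylsilane; 7 pentane-2,4-dione
Product: 8 3-[(3E)-5-(tert-butyldiphenylsilyloxy)-3-methylpent-3-en-1-yl]pentane-2,4-dione
Conditions: K2CO3, acetone, reflux (7 in excess)
Reagents that add atoms: none
Why: C-alkylation (SN2) of the soft, weakly basic acetylacetone enolate by the primary iodide, with excess diketone against dialkylation; C9 is not a stereocentre because both acyl groups are the same.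

Step 6
Reactants: 8 3-[(3E)-5-(tert-butyldiphenylsilyloxy)-3-methylpent-3-en-1-yl]pentane-2,4-dione
Product: 9 (2E)-3-[(3E)-5-(tert-butyldiphenylsilyloxy)-3-methylpent-3-en-1-yl]-4-oxopent-2-en-2-yl trifluoromethanesulfonate
Conditions: DBU, CH2Cl2, -78 °C; then Tf2O, -78 to -20 °C
Reagents that add atoms: trifluoromethanesulfonic anhydride O=S(=O)(OS(=O)(=O)C(F)(F)F)C(F)(F)F
Why: Stereoselective enol triflate formation of a 1,3-dicarbonyl compound, in which O-triflation of the metal-free amidinium enolate (not held in the chelated U shape) should place OTf anti to the remaining acetyl group (E), the geometry that later puts the tether trans to C8.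

Step 7
Reactants: 10 dimethyl (2S)-2-hydroxybutanedioate [dimethyl (S)-malate]
Product: 11 dimethyl (2S,3R)-2-hydroxy-3-(prop-2-en-1-yl)butanedioate
Conditions: LDA (2.1 equiv), THF, -78 to -20 °C; then allyl bromide, -78 °C to rt
Reagents that add atoms: allyl bromide C=CCBr
Why: Fráter-Seebach alkylation, in which the lithium alkoxide enolate takes allyl bromide anti to the C2 oxygen and so sets C3 as R.

Step 8
Reactants: 11 dimethyl (2S,3R)-2-hydroxy-3-(prop-2-en-1-yl)butanedioate
Product: 12 dimethyl (2S,3S)-2-hydroxy-3-methyl-3-(prop-2-en-1-yl)butanedioate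
Conditions: LDA (2.2 equiv), THF/DMPU, -78 to -20 °C; then MeI, -78 to 0 °C
Reagents that add atoms: iodomethane CI
Why: Second Fráter-Seebach alkylation, in which the tetrasubstituted alkoxide enolate is methylated again anti to the alkoxide, so the order allyl then methyl fixes the quaternary centre that becomes (4S).

Step 9
Reactants: 12 dimethyl (2S,3S)-2-hydroxy-3-methyl-3-(prop-2-en-1-yl)butanedioate
Product: 13 (2S,3S)-2-hydroxy-3-(methoxycarbonyl)-3-methylhex-5-enoic acid
Conditions: LiOH (1.05 equiv), THF/H2O, 0 °C; then dilute HCl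
Reagents that add atoms: lithium hydroxide [Li+].[OH-]
Why: Chemoselective saponification, since hydroxide attacks the unhindered, inductively activated α-hydroxy ester and not the neopentyl-type ester on the quaternary carbon; no stereocentre is touched.

Step 10
Reactants: 13 (2S,3S)-2-hydroxy-3-(methoxycarbonyl)-3-methylhex-5-enoic acid
Product: 14 methyl (2S)-2-formyl-2-methylpent-4-enoate
Conditions: Pb(OAc)4, CH2Cl2, 0 °C to rt
Reagents that add atoms: none
Why: Oxidative decarboxylation of the α-hydroxy acid by Pb(OAc)4 gives the aldehyde, whose quaternary α-carbon cannot epimerise.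

Step 11
Reactants: 14 methyl (2S)-2-formyl-2-methylpent-4-enoate
Product: 15 methyl (2S,3E)-2-methyl-4-(phenylsulfonyl)-2-(prop-2-en-1-yl)but-3-enoate
Conditions: diethyl [(phenylsulfonyl)methyl]phosphonate, LiCl, DBU, MeCN, rt
Reagents that add atoms: diethyl [(phenylsulfonyl)methyl]phosphonate CCOP(=O)(CS(=O)(=O)c1ccccc1)OCC
Why: Horner-Wadsworth-Emmons olefination with a sulfonyl-stabilised phosphonate under Masamune-Roush conditions gives the E vinyl sulfone, and the quaternary γ-carbon rules out isomerisation to an allyl sulfone.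

Step 12
Reactants: 15 methyl (2S,3E)-2-methyl-4-(phenylsulfonyl)-2-(prop-2-en-1-yl)but-3-enoate; 9 (2E)-3-[(3E)-5-(tert-butyldiphenylsilyloxy)-3-methylpent-3-en-1-yl]-4-oxopent-2-en-2-yl trifluoromethanesulfonate
Product: 17 methyl (2S,6E,10E)-7-acetyl-12-(tert-butyldiphenylsilyloxy)-2,6,10-trimethyl-2-[(E)-2-(phenylsulfonyl)ethenyl]dodeca-6,10-dienoate, via B-alkyl-9-BBN adduct 16 (not isolated)
Conditions: 9-BBN, THF, rt; then 9, PdCl2(dppf) (cat.), AsPh3 (cat.), K3PO4 (aq.), DMF, rt
Reagents that add atoms: none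
Why: Hydroboration with 9-BBN takes only the terminal allyl alkene (anti-Markovnikov), and B-alkyl Suzuki-Miyaura coupling with the β-triflyloxy enone then forms C1-C10 with retention of the E geometry, which is the convergent union of the two fragments.

Step 13
Reactants: 17 methyl (2S,6E,10E)-7-acetyl-12-(tert-butyldiphenylsilyloxy)-2,6,10-trimethyl-2-[(E)-2-(phenylsulfonyl)ethenyl]dodeca-6,10-dienoate
Product: 18 methyl (2S,6E,10E)-7-[1-(tert-butyldimethylsilyloxy)ethenyl]-12-(tert-butyldiphenylsilyloxy)-2,6,10-trimethyl-2-[(E)-2-(phenylsulfonyl)ethenyl]dodeca-6,10-dienoate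
Conditions: TBSOTf, Et3N, CH2Cl2, -78 to 0 °C
Reagents that add atoms: tert-butyldimethylsilyl trifluoromethanesulfonate CC(C)(C)[Si](C)(C)OS(=O)(=O)C(F)(F)F
Why: Soft enolisation (silyl triflate, amine) of the methyl ketone at C7 gives the cross-conjugated 2-silyloxy-1,3-diene without affecting the C9=C10 geometry or C4.

Step 14
Reactants: 18 methyl (2S,6E,10E)-7-[1-(tert-butyldimethylsilyloxy)ethenyl]-12-(tert-butyldiphenylsilyloxy)-2,6,10-trimethyl-2-[(E)-2-(phenylsulfonyl)ethenyl]dodeca-6,10-dienoate
Product: 19 methyl (13E)-8-(tert-butyldimethylsilyloxy)-15-(tert-butyldiphenylsilyloxy)-6α-(phenylsulfonyl)-17-norlabda-8,13-dien-19-oate (4S; 5α-H; 10β-CH3; trans-fused)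
Conditions: toluene (0.005 M), BHT (cat.), Et3N (trace), sealed tube, 160 °C
Reagents that add atoms: none
Why: Thermal, concerted but asynchronous intramolecular [4+2] cycloaddition of the 2-silyloxydiene (C7=C8-C9=C10) to the E vinyl sulfone (C5=C6), the known Diels-Alder reaction of trienes that carry a vinyl sulfone as an ethylene equivalent. Ring B is the new cyclohexene (bonds C5-C10 and C6-C7), and ring A closes at the same time through the C5-C10 bond as the six-membered ring spanned by the C1-C4 tether, in the fused mode with a chair-like tether. C10 and C5 should come out trans (10β-CH3, 5α-H) because the tether sits trans to C8 on the C9=C10 bond and stays exo while the sulfone is endo, the tether-endo (cis-fused) alternative being crowded by the quaternary C4 and the C9 side chain. The absolute sense at C5 and C10 is relayed from the (4S) centre: in the chair tether the flatter CO2Me should take the pseudoaxial site next to the incoming C10 methyl and the C4 methyl the pseudoequatorial one, so one diene face is preferred. C6 (sulfone α) is a transient centre removed in step 15, and C9 stays sp2 until step 16. The step needs tether-exo/sulfone-endo and π-facial selectivity, both of which rest on the substrate (E tetrasubstituted diene terminus, quaternary C4), while the sulfone keeps the temperature below that of 1,5-hydrogen shifts of the diene.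

Step 15
Reactants: 19 methyl (13E)-8-(tert-butyldimethylsilyloxy)-15-(tert-butyldiphenylsilyloxy)-6α-(phenylsulfonyl)-17-norlabda-8,13-dien-19-oate
Product: 20 methyl (13E)-8-(tert-butyldimethylsilyloxy)-15-(tert-butyldiphenylsilyloxy)-17-norlabda-8,13-dien-19-oate (4S; 5α-H; 10β-CH3)
Conditions: Na(Hg) (6% Na), Na2HPO4, MeOH/THF, -20 °C
Reagents that add atoms: none
Why: Reductive desulfonylation by electron transfer from sodium amalgam cleaves the C6-S bond and the buffer protonates C6, so the activating group leaves without touching the silyl enol ether or the hindered ester.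

Step 16
Reactants: 20 methyl (13E)-8-(tert-butyldimethylsilyloxy)-15-(tert-butyldiphenylsilyloxy)-17-norlabda-8,13-dien-19-oate
Product: 21 methyl (13E)-15-hydroxy-8-oxo-17-norlabd-13-en-19-oate (4S; 5α-H; 9α-H; 10β-CH3)
Conditions: TBAF, THF, 0 °C to rt; then K2CO3, MeOH, rt
Reagents that add atoms: none
Why: Fluoride-mediated desilylation frees the 8-ketone and the C15 alcohol, and base equilibration through the enolate places the C9 side chain equatorial (9α-H), the favoured epimer of the trans-decalone (thermodynamic control).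

Step 17
Reactants: 21 methyl (13E)-15-hydroxy-8-oxo-17-norlabd-13-en-19-oate
Product: 22 methyl isocupressate [methyl (13E)-15-hydroxylabda-8(17),13-dien-19-oate; 4S,5R,9S,10R]
Conditions: Ph3PCH3Br, KOtBu (excess), toluene/THF, rt to 80 °C
Reagents that add atoms: methyltriphenylphosphonium bromide C[P+](c1ccccc1)(c1ccccc1)c1ccccc1.[Br-]
Why: Wittig methylenation of the unconjugated 8-ketone with excess ylide, which tolerates the alkoxide and the hindered axial ester; C9 is already the stable epimer, so reversible enolisation does no harm.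

Step 18
Reactants: 22 methyl isocupressate; 23 hexadecanoyl chloride
Product: 24 methyl (13E)-15-(hexadecanoyloxy)labda-8(17),13-dien-19-oate (4S,5R,9S,10R; target)
Conditions: pyridine, DMAP (cat.), CH2Cl2, 0 °C to rt
Reagents that add atoms: none
Why: DMAP-catalysed acylation of the primary allylic alcohol by the acid chloride, with no stereocentre or alkene affected.

**Compound list**
1 | tert-butyl(but-3-yn-1-yloxy)dimethylsilane | C#CCCO[Si](C)(C)C(C)(C)C | starting material
2 | (E)-[4-(tert-butyldimethylsilyloxy)-2-methylbut-1-en-1-yl]dimethylalane | C[Al](C)/C=C(\C)CCO[Si](C)(C)C(C)(C)C | intermediate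
3 | (E)-5-(tert-butyldimethylsilyloxy)-3-methylpent-2-en-1-ol | OC/C=C(\C)CCO[Si](C)(C)C(C)(C)C | intermediate
4 | (E)-5-(tert-butyldimethylsilyloxy)-1-(tert-butyldiphenylsilyloxy)-3-methylpent-2-ene | CC(C)(C)[Si](C)(C)OCC/C(C)=C/CO[Si](c1ccccc1)(c1ccccc1)C(C)(C)C | intermediate
5 | (E)-5-(tert-butyldiphenylsilyloxy)-3-methylpent-3-en-1-ol | OCC/C(C)=C/CO[Si](c1ccccc1)(c1ccccc1)C(C)(C)C | intermediate
6 | (E)-tert-butyl[(5-iodo-3-methylpent-2-en-1-yl)oxy]diphenylsilane | ICC/C(C)=C/CO[Si](c1ccccc1)(c1ccccc1)C(C)(C)C | intermediate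
7 | pentane-2,4-dione | CC(=O)CC(C)=O | starting material
8 | 3-[(3E)-5-(tert-butyldiphenylsilyloxy)-3-methylpent-3-en-1-yl]pentane-2,4-dione | CC(=O)C(CC/C(C)=C/CO[Si](c1ccccc1)(c1ccccc1)C(C)(C)C)C(C)=O | intermediate
9 | (2E)-3-[(3E)-5-(tert-butyldiphenylsilyloxy)-3-methylpent-3-en-1-yl]-4-oxopent-2-en-2-yl trifluoromethanesulfonate | CC(=O)/C(CC/C(C)=C/CO[Si](c1ccccc1)(c1ccccc1)C(C)(C)C)=C(/OS(=O)(=O)C(F)(F)F)C | intermediate
10 | dimethyl (2S)-2-hydroxybutanedioate | COC(=O)C[C@H](O)C(=O)OC | starting material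
11 | dimethyl (2S,3R)-2-hydroxy-3-(prop-2-en-1-yl)butanedioate | COC(=O)[C@@H](O)[C@@H](CC=C)C(=O)OC | intermediate
12 | dimethyl (2S,3S)-2-hydroxy-3-methyl-3-(prop-2-en-1-yl)butanedioate | COC(=O)[C@@H](O)[C@@](CC=C)(C)C(=O)OC | intermediate
13 | (2S,3S)-2-hydroxy-3-(methoxycarbonyl)-3-methylhex-5-enoic acid | OC(=O)[C@@H](O)[C@@](CC=C)(C)C(=O)OC | intermediate
14 | methyl (2S)-2-formyl-2-methylpent-4-enoate | O=C[C@@](CC=C)(C)C(=O)OC | intermediate
15 | methyl (2S,3E)-2-methyl-4-(phenylsulfonyl)-2-(prop-2-en-1-yl)but-3-enoate | C=CC[C@](/C=C/S(=O)(=O)c1ccccc1)(C)C(=O)OC | intermediate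
16 | methyl (2S,3E)-2-[3-(9-borabicyclo[3.3.1]nonan-9-yl)propyl]-2-methyl-4-(phenylsulfonyl)but-3-enoate | B1(CCC[C@](/C=C/S(=O)(=O)c3ccccc3)(C)C(=O)OC)C2CCCC1CCC2 | intermediate
17 | methyl (2S,6E,10E)-7-acetyl-12-(tert-butyldiphenylsilyloxy)-2,6,10-trimethyl-2-[(E)-2-(phenylsulfonyl)ethenyl]dodeca-6,10-dienoate | CC(=O)/C(CC/C(C)=C/CO[Si](c1ccccc1)(c1ccccc1)C(C)(C)C)=C(/CCC[C@](/C=C/S(=O)(=O)c1ccccc1)(C)C(=O)OC)C | intermediate
18 | methyl (2S,6E,10E)-7-[1-(tert-butyldimethylsilyloxy)ethenyl]-12-(tert-butyldiphenylsilyloxy)-2,6,10-trimethyl-2-[(E)-2-(phenylsulfonyl)ethenyl]dodeca-6,10-dienoate | C=C(O[Si](C)(C)C(C)(C)C)/C(CC/C(C)=C/CO[Si](c1ccccc1)(c1ccccc1)C(C)(C)C)=C(/CCC[C@](/C=C/S(=O)(=O)c1ccccc1)(C)C(=O)OC)C | intermediate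
19 | methyl (13E)-8-(tert-butyldimethylsilyloxy)-15-(tert-butyldiphenylsilyloxy)-6α-(phenylsulfonyl)-17-norlabda-8,13-dien-19-oate (4S; 5α-H; 10β-CH3) | C1(CC/C(C)=C/CO[Si](c3ccccc3)(c3ccccc3)C(C)(C)C)=C(O[Si](C)(C)C(C)(C)C)C[C@H](S(=O)(=O)c3ccccc3)[C@@H]2[C@]1(C)CCC[C@]2(C)C(=O)OC | intermediate
20 | methyl (13E)-8-(tert-butyldimethylsilyloxy)-15-(tert-butyldiphenylsilyloxy)-17-norlabda-8,13-dien-19-oate (4S; 5α-H; 10β-CH3) | C1(CC/C(C)=C/CO[Si](c3ccccc3)(c3ccccc3)C(C)(C)C)=C(O[Si](C)(C)C(C)(C)C)CC[C@@H]2[C@]1(C)CCC[C@]2(C)C(=O)OC | intermediate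
21 | methyl (13E)-15-hydroxy-8-oxo-17-norlabd-13-en-19-oate (4S; 5α-H; 9α-H; 10β-CH3) | O=C1CC[C@@H]2[C@](C)(CCC[C@]2(C)C(=O)OC)[C@H]1CC/C(C)=C/CO | intermediate
22 | methyl isocupressate [methyl (13E)-15-hydroxylabda-8(17),13-dien-19-oate; 4S,5R,9S,10R] | C=C1CC[C@@H]2[C@](C)(CCC[C@]2(C)C(=O)OC)[C@H]1CC/C(C)=C/CO | intermediate
23 | hexadecanoyl chloride | CCCCCCCCCCCCCCCC(=O)Cl | starting material
24 | methyl (13E)-15-(hexadecanoyloxy)labda-8(17),13-dien-19-oate (4S,5R,9S,10R) | C=C1CC[C@@H]2[C@](C)(CCC[C@]2(C)C(=O)OC)[C@H]1CC/C(C)=C/COC(=O)CCCCCCCCCCCCCCC | target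

**Step count and risks**
Total: 18 steps. Longest linear sequence: 13 steps (steps 1-6 and 12-18). The malate branch (steps 7-11) joins at step 12.

Steps most likely to fail:

Step 14. Desilylation or a 1,5-hydrogen shift of the 2-silyloxydiene may outrun a cycloaddition that the tether forces into the electronically less favoured orientation. Separately, π-facial discrimination by C4 (CO2Me against CH3 for the pseudoaxial site) may be incomplete; that would cost material as a separable diastereomer and is not repaired by this fallback. The fallback changes the diene to a thermally robust, less polarised 2-(trimethylsilylmethyl)diene, which also changes how C8=C17 and C9 are made. It sets out from 17. Kinetic enolisation at C7 (KHMDS, PhNTf2, THF, -78 °C) should give the dienyl triflate F1. Coupling with Me3SiCH2MgCl under Pd(PPh3)4 catalysis at 0 °C should give the allylsilane triene F2. Heating in toluene (170 °C) should give the allylsilane cycloadduct F3 with the C8=C9 double bond. Sodium amalgam as in step 15 should give the desulfonylated allylsilane F4. Protodesilylation (CF3CO2H, CH2Cl2, -20 °C) should protonate C9 from the α face, anti to the axial C10 methyl, and move the double bond to C8=C17, giving the TBDPS ether of methyl isocupressate F5. TBAF then gives 22, where the route is rejoined before step 18.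

Step 6. O-sulfonylation may run through a chelated or equilibrating enolate and give the Z triflate or an E/Z mixture; that would put the tether cis to C8 and lead to cis-fused adducts or none. The fallback fixes the geometry on a β-keto amide, whose two carbonyl groups differ and whose amine-base sulfonylation is E-selective by dipole minimisation, and completes the acetyl group afterwards. It sets out from 6. Alkylation of commercial N-methoxy-N-methyl-3-oxobutanamide (K2CO3, acetone) should give the β-keto Weinreb amide F6. TsCl, N-methylimidazole and Et3N should give the E enol tosylate F7. B-alkyl Suzuki-Miyaura coupling with the borane 16 should give the tetrasubstituted unsaturated Weinreb amide F8. MeMgBr (THF, -78 to 0 °C) should convert the amide into the methyl ketone 17, where the route is rejoined before step 13.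

Step 12. Hydrolysis of the β-triflyloxy enone by the aqueous base and protodeboronation of 16 may compete with a slow transmetalation at the tetrasubstituted carbon. The fallback is a base-free organozinc coupling. It sets out from the borane 16 (made from 15 as in step 12). Iodinolysis (I2, NaOMe, MeOH, 0 °C) should give the primary iodide F9. Zinc insertion (Zn dust, LiCl, THF) should give the alkylzinc iodide F10, which tolerates the ester and the vinyl sulfone. Negishi coupling with 9 (Pd(OAc)2, SPhos, THF, rt) should give 17, where the route is rejoined before step 13.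

Further compounds
F1 | step 14 | methyl (2S,6E,10E)-12-(tert-butyldiphenylsilyloxy)-2,6,10-trimethyl-2-[(E)-2-(phenylsulfonyl)ethenyl]-7-[1-(trifluoromethanesulfonyloxy)ethenyl]dodeca-6,10-dienoate | C=C(OS(=O)(=O)C(F)(F)F)/C(CC/C(C)=C/CO[Si](c1ccccc1)(c1ccccc1)C(C)(C)C)=C(/CCC[C@](/C=C/S(=O)(=O)c1ccccc1)(C)C(=O)OC)C
F2 | step 14 | methyl (2S,6E,10E)-12-(tert-butyldiphenylsilyloxy)-2,6,10-trimethyl-2-[(E)-2-(phenylsulfonyl)ethenyl]-7-[3-(trimethylsilyl)prop-1-en-2-yl]dodeca-6,10-dienoate | C=C(C[Si](C)(C)C)/C(CC/C(C)=C/CO[Si](c1ccccc1)(c1ccccc1)C(C)(C)C)=C(/CCC[C@](/C=C/S(=O)(=O)c1ccccc1)(C)C(=O)OC)C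
F3 | step 14 | methyl (13E)-15-(tert-butyldiphenylsilyloxy)-6α-(phenylsulfonyl)-17-(trimethylsilyl)labda-8,13-dien-19-oate (4S; 5α-H; 10β-CH3) | C1(CC/C(C)=C/CO[Si](c3ccccc3)(c3ccccc3)C(C)(C)C)=C(C[Si](C)(C)C)C[C@H](S(=O)(=O)c3ccccc3)[C@@H]2[C@]1(C)CCC[C@]2(C)C(=O)OC
F4 | step 14 | methyl (13E)-15-(tert-butyldiphenylsilyloxy)-17-(trimethylsilyl)labda-8,13-dien-19-oate (4S; 5α-H; 10β-CH3) | C1(CC/C(C)=C/CO[Si](c3ccccc3)(c3ccccc3)C(C)(C)C)=C(C[Si](C)(C)C)CC[C@@H]2[C@]1(C)CCC[C@]2(C)C(=O)OC
F5 | step 14 | methyl (13E)-15-(tert-butyldiphenylsilyloxy)labda-8(17),13-dien-19-oate (4S,5R,9S,10R) | C=C1CC[C@@H]2[C@](C)(CCC[C@]2(C)C(=O)OC)[C@H]1CC/C(C)=C/CO[Si](c3ccccc3)(c3ccccc3)C(C)(C)C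
F6 | step 6 | 2-[(3E)-5-(tert-butyldiphenylsilyloxy)-3-methylpent-3-en-1-yl]-N-methoxy-N-methyl-3-oxobutanamide | CC(=O)C(CC/C(C)=C/CO[Si](c1ccccc1)(c1ccccc1)C(C)(C)C)C(=O)N(C)OC
F7 | step 6 | (2E)-3-[(3E)-5-(tert-butyldiphenylsilyloxy)-3-methylpent-3-en-1-yl]-4-[methoxy(methyl)amino]-4-oxobut-2-en-2-yl 4-methylbenzenesulfonate | CON(C)C(=O)/C(CC/C(C)=C/CO[Si](c1ccccc1)(c1ccccc1)C(C)(C)C)=C(/OS(=O)(=O)c1ccc(C)cc1)C
F8 | step 6 | methyl (2S,6E,10E)-12-(tert-butyldiphenylsilyloxy)-7-[methoxy(methyl)carbamoyl]-2,6,10-trimethyl-2-[(E)-2-(phenylsulfonyl)ethenyl]dodeca-6,10-dienoate | CON(C)C(=O)/C(CC/C(C)=C/CO[Si](c1ccccc1)(c1ccccc1)C(C)(C)C)=C(/CCC[C@](/C=C/S(=O)(=O)c1ccccc1)(C)C(=O)OC)C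
F9 | step 12 | methyl (2S,3E)-2-(3-iodopropyl)-2-methyl-4-(phenylsulfonyl)but-3-enoate | ICCC[C@](/C=C/S(=O)(=O)c1ccccc1)(C)C(=O)OC
F10 | step 12 | [(4S,5E)-4-(methoxycarbonyl)-4-methyl-6-(phenylsulfonyl)hex-5-en-1-yl]zinc iodide | I[Zn]CCC[C@](/C=C/S(=O)(=O)c1ccccc1)(C)C(=O)OC
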